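Ring A is disconnected across C8a–C4a, C5–C6 and C8a–C8, so the whole phloroglucinol core is made de novo. Its contiguous pattern C8a(O)–C4a(C4)–C5(OMe)–C6(alkyl)–C7(O)–C8(H) is what a vinylketene and an alkynyl ether give on thermal benzannulation. One operation therefore builds ring A fully substituted and joins the two chiral halves. These are a 2-alkyl-3-siloxycyclobutenone carrying the lavandulyl hydrate side chain (stereocentre from an Evans alkylation) and a methoxyalkyne carrying C4, C3, the (R)-C2 carbinol (Brown allylation) and ring B. Ring C is closed afterwards by Mitsunobu etherification with inversion at C2, and C4 is oxidised to the ketone.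

Key step: step 14

Remark: the carbinol carbon that becomes C4 forms without control in step 12 and is drawn without configuration in 27, 28 and 30 to 36 (as is the transient ring carbon of 30); step 18 removes it.

Step 1
Reactants: 1 pent-4-ynoic acid; 2 (S)-4-benzyloxazolidin-2-one
Product: 4 (S)-4-benzyl-3-(pent-4-ynoyl)oxazolidin-2-one, via pivalic mixed anhydride 3 (not isolated)
Conditions: PivCl, Et3N, THF, −20 °C; then LiCl, 2, −20 °C to rt
Reagents that add atoms: none
Why: N-acylation of the oxazolidinone by a mixed anhydride formed in situ (LiCl-assisted imide formation) is the standard entry to Evans imides and tolerates the terminal alkyne.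

Step 2
Reactants: 4 (S)-4-benzyl-3-(pent-4-ynoyl)oxazolidin-2-one; 5 prenyl bromide
Product: 7 (S)-4-benzyl-3-[(2S)-5-methyl-2-(prop-2-yn-1-yl)hex-4-enoyl]oxazolidin-2-one, via sodium Z-enolate 6 (not isolated)
Conditions: NaN(SiMe3)2 (1.05 equiv), THF, −78 °C; then 5, −78 to −40 °C
Reagents that add atoms: none
Why: Evans asymmetric alkylation, in which the chelated Z-enolate is alkylated on the face opposite the benzyl group and so sets the (2S) centre; the imide α-C–H is far more acidic than the alkyne C–H, so one equivalent of base should enolise selectively.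

Step 3
Reactants: 7 (S)-4-benzyl-3-[(2S)-5-methyl-2-(prop-2-yn-1-yl)hex-4-enoyl]oxazolidin-2-one
Product: 8 methyl (2S)-5-methyl-2-(prop-2-yn-1-yl)hex-4-enoate
Conditions: MeOMgBr (from MeMgBr and MeOH), MeOH/CH2Cl2, 0 °C
Reagents that add atoms: methanol (delivered as MeOMgBr), CO
Why: transesterification with bromomagnesium methoxide attacks the exocyclic imide carbonyl, giving the ester without epimerisation and returning the auxiliary.

Step 4
Reactants: 8 methyl (2S)-5-methyl-2-(prop-2-yn-1-yl)hex-4-enoate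
Product: 10 (3S)-2,6-dimethyl-3-(prop-2-yn-1-yl)hept-5-en-2-ol, via methyl ketone 9 (not isolated)
Conditions: MeMgBr (5 equiv), CeCl3 (anhydrous), THF, −78 to 0 °C
Reagents that add atoms: methylmagnesium bromide, C[Mg]Br
Why: double Grignard addition to the ester; the cerium reagent suppresses enolisation of the intermediate ketone so the adjacent stereocentre should not epimerise, and the equivalent consumed by the alkyne C–H is returned on work-up.

Step 5
Reactants: 10 (3S)-2,6-dimethyl-3-(prop-2-yn-1-yl)hept-5-en-2-ol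
Product: 11 triethylsilyl ether of 10
Conditions: TESOTf, 2,6-lutidine, CH2Cl2, −78 to 0 °C
Reagents that add atoms: triethylsilyl triflate, CC[Si](CC)(CC)OS(=O)(=O)C(F)(F)F
Why: a silyl triflate with a hindered pyridine base is the standard silylation of a tertiary carbinol and masks it against the organolithium, ketene and vinylketene chemistry that follows.

Step 6
Reactants: 11 triethylsilyl ether of 10
Product: 14 (4S)-7-methyl-4-[2-(triethylsilyloxy)propan-2-yl]-1-(triisopropylsilyloxy)oct-6-en-1-yne, via lithium acetylide 12 (not isolated), via lithium ynolate 13 (not isolated)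
Conditions: n-BuLi, THF, −78 °C; LiOOt-Bu (from t-BuOOH and LiN(SiMe3)2), −78 to 0 °C; TIPSOTf, −78 to 0 °C
Reagents that add atoms: lithium tert-butyl peroxide, CC(C)(C)OO[Li]; triisopropylsilyl triflate, CC(C)[Si](C(C)C)(C(C)C)OS(=O)(=O)C(F)(F)F
Why: oxidation of a lithium acetylide to the ynolate by lithium tert-butyl peroxide followed by O-silylation with a bulky silyl triflate is the established one-pot synthesis of siloxyalkynes (Julia ynolate oxidation).

Step 7
Reactants: 14 siloxyalkyne; 15 diketene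
Product: 17 3-(triisopropylsilyloxy)-2-{(2S)-5-methyl-2-[2-(triethylsilyloxy)propan-2-yl]hex-4-en-1-yl}cyclobut-2-en-1-one, via ketene 16 (not isolated)
Conditions: 15 (excess) cracked at about 550 °C (hot quartz tube), ketene gas passed into 14, CH2Cl2, 0 °C to rt; surplus ketene led to a trap; concentrated and used crude
Reagents that add atoms: none
Why: each molecule of 15 cracks to two of ketene, one of which is taken up in a ketene–alkyne [2+2] cycloaddition polarised by the siloxy donor, in which the alkyl-bearing alkyne carbon bonds to the ketene carbonyl carbon and gives the 2-alkyl-3-siloxycyclobutenone regiochemistry; the product is moisture-sensitive and is kept dry.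

Step 8
Reactants: 18 2,4-dihydroxybenzaldehyde
Product: 19 2,4-bis(triisopropylsilyloxy)benzaldehyde
Conditions: TIPSCl (2.4 equiv), imidazole, DMAP (cat.), DMF, rt to 40 °C
Reagents that add atoms: triisopropylsilyl chloride, CC(C)[Si](Cl)(C(C)C)C(C)C
Why: imidazole-mediated silylation of both phenols; the hydrogen-bonded ortho hydroxyl needs the nucleophilic catalyst and mild warming.

Step 9
Reactants: 19 2,4-bis(triisopropylsilyloxy)benzaldehyde; 20 allylmagnesium bromide
Product: 22 (1R)-1-[2,4-bis(triisopropylsilyloxy)phenyl]but-3-en-1-ol, via B-allyldiisopinocampheylborane 21 (not isolated)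
Conditions: (+)-Ipc2BOMe, 20, Et2O, −78 °C to rt; then 19, −78 °C; then HOCH2CH2NH2, rt
Reagents that add atoms: none
Why: Brown asymmetric allylboration through a chair six-membered transition state; the allylborane derived from (−)-α-pinene attacks the Re face of aryl aldehydes, which sets the (R) carbinol, and the non-oxidative amino alcohol work-up spares the aryl silyl ethers.

Step 10
Reactants: 22 (1R)-1-[2,4-bis(triisopropylsilyloxy)phenyl]but-3-en-1-ol
Product: 23 triethylsilyl ether of 22
Conditions: TESCl, imidazole, DMF, 0 °C to rt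
Reagents that add atoms: triethylsilyl chloride, CC[Si](Cl)(CC)CC
Why: standard silylation of a secondary alcohol; the triethylsilyl group is chosen because it can later be removed in the presence of tert-butyldimethylsilyl and aryl triisopropylsilyl ethers.

Step 11
Reactants: 23 triethylsilyl ether of 22
Product: 24 (3R)-3-[2,4-bis(triisopropylsilyloxy)phenyl]-3-(triethylsilyloxy)propanal
Conditions: OsO4 (2 mol%), NaIO4, 2,6-lutidine, dioxane/H2O, rt
Reagents that add atoms: osmium tetroxide (oxygen donor, turned over by periodate), O=[Os](=O)(=O)=O; sodium periodate, [Na+].[O-]I(=O)(=O)=O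
Why: Lemieux–Johnson cleavage (dihydroxylation then periodate glycol cleavage, lutidine-buffered) is preferred to ozone because of the electron-rich arene; the β-silyloxy aldehyde is used promptly.

Step 12
Reactants: 24 (3R)-3-[2,4-bis(triisopropylsilyloxy)phenyl]-3-(triethylsilyloxy)propanal; 25 chloroacetaldehyde dimethyl acetal
Product: 27 (5R)-5-[2,4-bis(triisopropylsilyloxy)phenyl]-1-methoxy-5-(triethylsilyloxy)pent-1-yn-3-ol (epimers at C3), via lithium methoxyacetylide 26 (not isolated)
Conditions: 25, LiNEt2 (3 equiv, from Et2NH and n-BuLi), THF, −78 to 0 °C; then 24, −78 °C; NaHCO3 (aq) quench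
Reagents that add atoms: none
Why: 1,2-addition of lithium methoxyacetylide (from the chloroacetal by two eliminations and a deprotonation) to the aldehyde at low temperature; the new carbinol forms as epimers, which is harmless since it ends as the C4 ketone, and acid is excluded to avoid Meyer–Schuster rearrangement.

Step 13
Reactants: 27 propargylic alcohol
Product: 28 tert-butyldimethylsilyl ether of 27
Conditions: TBSCl, imidazole, DMAP (cat.), DMF, 0 °C to rt
Reagents that add atoms: tert-butyldimethylsilyl chloride, CC(C)(C)[Si](C)(C)Cl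
Why: silylation under basic conditions converts the acid-labile alkoxyethynyl carbinol into a robust silyl ether that will survive heating.

Step 14
Reactants: 17 cyclobutenone; 28 methoxyalkyne
Product: 33 2-{(3R)-3-[2,4-bis(triisopropylsilyloxy)phenyl]-1-(tert-butyldimethylsilyloxy)-3-(triethylsilyloxy)propyl}-3-methoxy-4-{(2S)-5-methyl-2-[2-(triethylsilyloxy)propan-2-yl]hex-4-en-1-yl}-5-(triisopropylsilyloxy)phenol, via vinylketene 29 (not isolated), via vinylcyclobutenone 30 (not isolated), via dienylketene 31 (not isolated), via cyclohexadienone 32 (not isolated)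
Conditions: 17 added slowly to 28 (1.2 equiv, about 1 M), degassed toluene, 80 °C, then 110 °C
Reagents that add atoms: none
Why: Danheiser benzannulation: 17 opens by 4π electrocyclic ring opening to the (2-siloxyvinyl)ketene 29, whose ketene C=C adds the methoxyalkyne in a polarised [2+2] (nucleophilic alkyne carbon to the ketene carbonyl carbon, C4a to C8a, and the methoxy-bearing carbon to the ketene α-carbon, C5 to C6) to give 30, and a second 4π opening cleaves the old C8a–C6 bond to give dienylketene 31. Ring A is then closed by thermal 6π electrocyclisation, which forms C8a–C8 and gives cyclohexadienone 32, and this tautomerises to the phenol. The closest known reaction type is the thermal aromatic annulation of cyclobutenones with alkoxy- and siloxyalkynes to give resorcinol monoethers. No stereocentre is formed, and the three existing ones are remote from the reacting atoms and should be untouched. The step needs the regiochemistry of the ketene–alkyne cycloaddition, which the donor polarisation of the ynol ether secures, and it needs bimolecular capture of 29 to outrun intramolecular ketene–olefin cycloaddition onto the prenyl group, which a concentrated solution and an excess of the strongly ketenophilic alkyne favour. A methyl ynol ether is used because it has no β-hydrogen for the retro-ene loss of alkene that limits ethyl ynol ethers on heating.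

Step 15
Reactants: 33 benzannulation phenol
Product: 34 2-{(3R)-3-[2,4-bis(triisopropylsilyloxy)phenyl]-1-(tert-butyldimethylsilyloxy)-3-hydroxypropyl}-3-methoxy-4-{(2S)-5-methyl-2-[2-(triethylsilyloxy)propan-2-yl]hex-4-en-1-yl}-5-(triisopropylsilyloxy)phenol
Conditions: HF·pyridine, pyridine, THF, 0 °C
Reagents that add atoms: none
Why: kinetic desilylation, in which the secondary triethylsilyl ether is cleaved much faster than the tertiary triethylsilyl, the tert-butyldimethylsilyl and the aryl silyl ethers; any material that also loses the tertiary silyl group reacts the same way in step 16 and converges at 36.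

Step 16
Reactants: 34 phenol with free C2 carbinol
Product: 35 (2S)-2-[2,4-bis(triisopropylsilyloxy)phenyl]-4-(tert-butyldimethylsilyloxy)-5-methoxy-6-{(2S)-5-methyl-2-[2-(triethylsilyloxy)propan-2-yl]hex-4-en-1-yl}-7-(triisopropylsilyloxy)chroman
Conditions: PPh3, DIAD, toluene (0.01 M), 0 °C
Reagents that add atoms: none
Why: intramolecular Mitsunobu etherification (6-exo-tet), in which the C8a phenol displaces the oxyphosphonium at the benzylic carbon with inversion and turns the (R) carbinol into the (2S) flavan; low temperature, a non-polar solvent and the weakly donating silyloxy groups of ring B disfavour ionisation.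

Step 17
Reactants: 35 silylated flavan
Product: 36 (2S)-2-[2,4-bis(triisopropylsilyloxy)phenyl]-6-[(2S)-2-(2-hydroxypropan-2-yl)-5-methylhex-4-en-1-yl]-5-methoxy-7-(triisopropylsilyloxy)chroman-4-ol
Conditions: HF·pyridine, pyridine, THF, rt
Reagents that add atoms: none
Why: buffered acidic fluoride cleaves alkyl silyl ethers (secondary tert-butyldimethylsilyl and tertiary triethylsilyl) while sparing aryl silyl ethers, and the pyridine buffer limits ionisation of the electron-rich benzylic C4 carbinol.

Step 18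
Reactants: 36 flavan-4-ol
Product: 37 (2S)-2-[2,4-bis(triisopropylsilyloxy)phenyl]-6-[(2S)-2-(2-hydroxypropan-2-yl)-5-methylhex-4-en-1-yl]-5-methoxy-7-(triisopropylsilyloxy)chroman-4-one
Conditions: Dess–Martin periodinane, NaHCO3, CH2Cl2, 0 °C to rt
Reagents that add atoms: none
Why: Dess–Martin oxidation of the secondary benzylic alcohol under buffered conditions; both C4 epimers converge on one ketone and the tertiary alcohol is inert.

Step 19
Reactants: 37 tris-silylated flavanone
Product: 38 (2S)-2-(2,4-dihydroxyphenyl)-7-hydroxy-6-[(2S)-2-(2-hydroxypropan-2-yl)-5-methylhex-4-en-1-yl]-5-methoxychroman-4-one (CNP0298187.1)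
Conditions: Bu4NF/AcOH (1:1), THF, 0 °C
Reagents that add atoms: none
Why: fluoride cleavage of aryl silyl ethers is fast at 0 °C, and buffering with acetic acid keeps the medium non-basic so the flavanone should not open to the chalcone by retro-oxa-Michael reaction and C2 keeps its configuration.

Compound list
1 | pent-4-ynoic acid | C#CCCC(=O)O | starting material
2 | (S)-4-benzyloxazolidin-2-one | O=C1N[C@@H](Cc2ccccc2)CO1 | starting material
3 | pent-4-ynoic pivalic anhydride | C#CCCC(=O)OC(=O)C(C)(C)C | intermediate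
4 | (S)-4-benzyl-3-(pent-4-ynoyl)oxazolidin-2-one | C#CCCC(=O)N1[C@@H](Cc2ccccc2)COC1=O | intermediate
5 | prenyl bromide (1-bromo-3-methylbut-2-ene) | CC(C)=CCBr | starting material
6 | sodium Z-enolate of 4 | C#CC/C=C(\[O-])N1[C@@H](Cc2ccccc2)COC1=O.[Na+] | intermediate
7 | (S)-4-benzyl-3-[(2S)-5-methyl-2-(prop-2-yn-1-yl)hex-4-enoyl]oxazolidin-2-one | C#CC[C@H](CC=C(C)C)C(=O)N1[C@@H](Cc2ccccc2)COC1=O | intermediate
8 | methyl (2S)-5-methyl-2-(prop-2-yn-1-yl)hex-4-enoate | C#CC[C@H](CC=C(C)C)C(=O)OC | intermediate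
9 | (3S)-6-methyl-3-(prop-2-yn-1-yl)hept-5-en-2-one | C#CC[C@H](CC=C(C)C)C(C)=O | intermediate
10 | (3S)-2,6-dimethyl-3-(prop-2-yn-1-yl)hept-5-en-2-ol | C#CC[C@H](CC=C(C)C)C(C)(C)O | intermediate
11 | triethylsilyl ether of 10 | C#CC[C@H](CC=C(C)C)C(C)(C)O[Si](CC)(CC)CC | intermediate
12 | lithium acetylide of 11 | [Li]C#CC[C@H](CC=C(C)C)C(C)(C)O[Si](CC)(CC)CC | intermediate
13 | lithium ynolate from 12 | [Li]OC#CC[C@H](CC=C(C)C)C(C)(C)O[Si](CC)(CC)CC | intermediate
14 | (4S)-7-methyl-4-[2-(triethylsilyloxy)propan-2-yl]-1-(triisopropylsilyloxy)oct-6-en-1-yne | CC(C)[Si](OC#CC[C@H](CC=C(C)C)C(C)(C)O[Si](CC)(CC)CC)(C(C)C)C(C)C | intermediate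
15 | diketene (4-methyleneoxetan-2-one) | C=C1CC(=O)O1 | starting material
16 | ketene | C=C=O | intermediate
17 | 3-(triisopropylsilyloxy)-2-{(2S)-5-methyl-2-[2-(triethylsilyloxy)propan-2-yl]hex-4-en-1-yl}cyclobut-2-en-1-one | O=C1CC(O[Si](C(C)C)(C(C)C)C(C)C)=C1C[C@H](CC=C(C)C)C(C)(C)O[Si](CC)(CC)CC | intermediate
18 | 2,4-dihydroxybenzaldehyde | O=Cc1ccc(O)cc1O | starting material
19 | 2,4-bis(triisopropylsilyloxy)benzaldehyde | O=Cc1ccc(O[Si](C(C)C)(C(C)C)C(C)C)cc1O[Si](C(C)C)(C(C)C)C(C)C | intermediate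
20 | allylmagnesium bromide | C=CC[Mg]Br | starting material
21 | B-allyldiisopinocampheylborane from (−)-α-pinene | C=CCB([C@H]1C[C@H]2C[C@@H]([C@@H]1C)C2(C)C)[C@H]1C[C@H]2C[C@@H]([C@@H]1C)C2(C)C | intermediate
22 | (1R)-1-[2,4-bis(triisopropylsilyloxy)phenyl]but-3-en-1-ol | C=CC[C@H](c1ccc(O[Si](C(C)C)(C(C)C)C(C)C)cc1O[Si](C(C)C)(C(C)C)C(C)C)O | intermediate
23 | triethylsilyl ether of 22 | C=CC[C@H](c1ccc(O[Si](C(C)C)(C(C)C)C(C)C)cc1O[Si](C(C)C)(C(C)C)C(C)C)O[Si](CC)(CC)CC | intermediate
24 | (3R)-3-[2,4-bis(triisopropylsilyloxy)phenyl]-3-(triethylsilyloxy)propanal | O=CC[C@H](c1ccc(O[Si](C(C)C)(C(C)C)C(C)C)cc1O[Si](C(C)C)(C(C)C)C(C)C)O[Si](CC)(CC)CC | intermediate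
25 | chloroacetaldehyde dimethyl acetal (2-chloro-1,1-dimethoxyethane) | COC(CCl)OC | starting material
26 | lithium methoxyacetylide | COC#C[Li] | intermediate
27 | (5R)-5-[2,4-bis(triisopropylsilyloxy)phenyl]-1-methoxy-5-(triethylsilyloxy)pent-1-yn-3-ol, epimers at C3 | COC#CC(O)C[C@H](c1ccc(O[Si](C(C)C)(C(C)C)C(C)C)cc1O[Si](C(C)C)(C(C)C)C(C)C)O[Si](CC)(CC)CC | intermediate
28 | tert-butyldimethylsilyl ether of 27 | COC#CC(O[Si](C)(C)C(C)(C)C)C[C@H](c1ccc(O[Si](C(C)C)(C(C)C)C(C)C)cc1O[Si](C(C)C)(C(C)C)C(C)C)O[Si](CC)(CC)CC | intermediate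
29 | (2-siloxyvinyl)ketene from ring opening of 17 | C=C(O[Si](C(C)C)(C(C)C)C(C)C)C(=C=O)C[C@H](CC=C(C)C)C(C)(C)O[Si](CC)(CC)CC | intermediate
30 | 4-vinylcyclobutenone from 29 and 28 | COC1=C(C(O[Si](C)(C)C(C)(C)C)C[C@H](c2ccc(O[Si](C(C)C)(C(C)C)C(C)C)cc2O[Si](C(C)C)(C(C)C)C(C)C)O[Si](CC)(CC)CC)C(=O)C1(C[C@H](CC=C(C)C)C(C)(C)O[Si](CC)(CC)CC)C(=C)O[Si](C(C)C)(C(C)C)C(C)C | intermediate
31 | dienylketene from ring opening of 30 | O=C=C(C(O[Si](C)(C)C(C)(C)C)C[C@H](c1ccc(O[Si](C(C)C)(C(C)C)C(C)C)cc1O[Si](C(C)C)(C(C)C)C(C)C)O[Si](CC)(CC)CC)/C(OC)=C(\C(=C)O[Si](C(C)C)(C(C)C)C(C)C)C[C@H](CC=C(C)C)C(C)(C)O[Si](CC)(CC)CC | intermediate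
32 | cyclohexa-2,4-dienone from 6π closure of 31 | O=C1CC(O[Si](C(C)C)(C(C)C)C(C)C)=C(C[C@H](CC=C(C)C)C(C)(C)O[Si](CC)(CC)CC)C(OC)=C1C(O[Si](C)(C)C(C)(C)C)C[C@H](c1ccc(O[Si](C(C)C)(C(C)C)C(C)C)cc1O[Si](C(C)C)(C(C)C)C(C)C)O[Si](CC)(CC)CC | intermediate
33 | pentasubstituted ring A phenol (benzannulation product) | COc1c(C[C@H](CC=C(C)C)C(C)(C)O[Si](CC)(CC)CC)c(O[Si](C(C)C)(C(C)C)C(C)C)cc(O)c1C(O[Si](C)(C)C(C)(C)C)C[C@H](c1ccc(O[Si](C(C)C)(C(C)C)C(C)C)cc1O[Si](C(C)C)(C(C)C)C(C)C)O[Si](CC)(CC)CC | intermediate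
34 | phenol with free (R)-C2 carbinol | COc1c(C[C@H](CC=C(C)C)C(C)(C)O[Si](CC)(CC)CC)c(O[Si](C(C)C)(C(C)C)C(C)C)cc(O)c1C(O[Si](C)(C)C(C)(C)C)C[C@H](c1ccc(O[Si](C(C)C)(C(C)C)C(C)C)cc1O[Si](C(C)C)(C(C)C)C(C)C)O | intermediate
35 | (2S)-flavan with C4 tert-butyldimethylsilyl ether | COc1c(C[C@H](CC=C(C)C)C(C)(C)O[Si](CC)(CC)CC)c(O[Si](C(C)C)(C(C)C)C(C)C)cc2c1C(O[Si](C)(C)C(C)(C)C)C[C@@H](c1ccc(O[Si](C(C)C)(C(C)C)C(C)C)cc1O[Si](C(C)C)(C(C)C)C(C)C)O2 | intermediate
36 | (2S)-tris(triisopropylsilyl) flavan-4-ol | COc1c(C[C@H](CC=C(C)C)C(C)(C)O)c(O[Si](C(C)C)(C(C)C)C(C)C)cc2c1C(O)C[C@@H](c1ccc(O[Si](C(C)C)(C(C)C)C(C)C)cc1O[Si](C(C)C)(C(C)C)C(C)C)O2 | intermediate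
37 | (2S)-tris(triisopropylsilyl) flavanone | COc1c(C[C@H](CC=C(C)C)C(C)(C)O)c(O[Si](C(C)C)(C(C)C)C(C)C)cc2c1C(=O)C[C@@H](c1ccc(O[Si](C(C)C)(C(C)C)C(C)C)cc1O[Si](C(C)C)(C(C)C)C(C)C)O2 | intermediate
38 | (2S)-2-(2,4-dihydroxyphenyl)-7-hydroxy-6-[(2S)-2-(2-hydroxypropan-2-yl)-5-methylhex-4-en-1-yl]-5-methoxychroman-4-one | COc1c(C[C@H](CC=C(C)C)C(C)(C)O)c(O)cc2c1C(=O)C[C@@H](c1ccc(O)cc1O)O2 | target

Total steps: 19. Longest linear sequence: 13 steps (steps 1 to 7, then 14 to 19); the other branch is steps 8 to 13.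

Steps most likely to fail

Step 14. The thermally formed vinylketene may be consumed by intramolecular ketene–olefin [2+2] cycloaddition onto the prenyl double bond, which sits on a three-atom tether. Alternatively, the hindered ynol ether may add too slowly, so that the ketene dimerises or acylates the product phenol. The fallback delays the trisubstituted olefin. From 4, alkylation with allyl bromide (NaN(SiMe3)2, THF, −78 °C) should give the allyl imide F1. The operations of steps 3 to 7 would then give the methyl ester F2, the carbinol F3, the triethylsilyl ether F4, the siloxyalkyne F5 and the cyclobutenone F6. Benzannulation of F6 with 28 under the conditions of step 14 should give the allyl phenol F7, since a monosubstituted olefin is a much poorer ketenophile. Cross-metathesis of F7 with 2-methylbut-2-ene (second-generation Grubbs catalyst RuCl2(=CHPh)(PCy3)(H2IMes), CH2Cl2, 40 °C) would install the prenyl terminus and return to 33.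

Step 16. Ionisation at the benzylic carbon, which is activated by the ortho and para oxygens of ring B, may precede displacement and cause loss of configuration at C2 or elimination. Displacement next to the ortho silyloxy group may also be slow. The fallback gives up substrate control at C2 and restores it by catalyst control. From 34, ring closure through the benzylic cation ((PhO)2P(O)OH cat., CH2Cl2, −20 °C) should give the flavan silyl ether F8 as C2 epimers. The operations of steps 17 and 18 would give the flavan-4-ol F9 and the C2-epimeric flavanone F10, which is 37 together with its 2R epimer. Kinetic resolution by asymmetric transfer hydrogenation (RhCl(Cp*)[(R,R)-TsDPEN], HCO2H/Et3N, EtOAc, rt) should reduce the 2R epimer to the cis-flavan-4-ol F11 and leave 37, where the route resumes.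

Step 17. Cleavage of the hindered benzylic C4 silyl ether may be slow, with competing loss of aryl silyl ethers or acid-promoted ionisation and elimination at C4. The fallback reverses the order of unmasking and oxidation. From 35, exhaustive desilylation under basic fluoride conditions (Bu4NF, THF, rt to 45 °C) should give the pentahydroxy flavan-4-ol F12; with no acid present and no carbonyl yet, neither C4 ionisation nor ring opening is available. Chemoselective oxidation of the benzylic carbinol of F12 with activated MnO2 (EtOAc, rt), which leaves phenols and the tertiary alcohol alone, would give 38 directly.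

Further compounds
F1 | step 14 | (S)-4-benzyl-3-[(2S)-2-(prop-2-yn-1-yl)pent-4-enoyl]oxazolidin-2-one | C#CC[C@H](CC=C)C(=O)N1[C@@H](Cc2ccccc2)COC1=O
F2 | step 14 | methyl (2S)-2-(prop-2-yn-1-yl)pent-4-enoate | C#CC[C@H](CC=C)C(=O)OC
F3 | step 14 | (3S)-2-methyl-3-(prop-2-yn-1-yl)hex-5-en-2-ol | C#CC[C@H](CC=C)C(C)(C)O
F4 | step 14 | triethylsilyl ether of F3 | C#CC[C@H](CC=C)C(C)(C)O[Si](CC)(CC)CC
F5 | step 14 | allyl-bearing siloxyalkyne | CC(C)[Si](OC#CC[C@H](CC=C)C(C)(C)O[Si](CC)(CC)CC)(C(C)C)C(C)C
F6 | step 14 | allyl-bearing 3-siloxycyclobutenone | O=C1CC(O[Si](C(C)C)(C(C)C)C(C)C)=C1C[C@H](CC=C)C(C)(C)O[Si](CC)(CC)CC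
F7 | step 14 | allyl analogue of phenol 33 | COc1c(C[C@H](CC=C)C(C)(C)O[Si](CC)(CC)CC)c(O[Si](C(C)C)(C(C)C)C(C)C)cc(O)c1C(O[Si](C)(C)C(C)(C)C)C[C@H](c1ccc(O[Si](C(C)C)(C(C)C)C(C)C)cc1O[Si](C(C)C)(C(C)C)C(C)C)O[Si](CC)(CC)CC
F8 | step 16 | flavan silyl ether, epimers at C2 | COc1c(C[C@H](CC=C(C)C)C(C)(C)O[Si](CC)(CC)CC)c(O[Si](C(C)C)(C(C)C)C(C)C)cc2c1C(O[Si](C)(C)C(C)(C)C)CC(c1ccc(O[Si](C(C)C)(C(C)C)C(C)C)cc1O[Si](C(C)C)(C(C)C)C(C)C)O2
F9 | step 16 | tris(triisopropylsilyl) flavan-4-ol, epimers at C2 | COc1c(C[C@H](CC=C(C)C)C(C)(C)O)c(O[Si](C(C)C)(C(C)C)C(C)C)cc2c1C(O)CC(c1ccc(O[Si](C(C)C)(C(C)C)C(C)C)cc1O[Si](C(C)C)(C(C)C)C(C)C)O2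
F10 | step 16 | tris(triisopropylsilyl) flavanone, epimers at C2 | COc1c(C[C@H](CC=C(C)C)C(C)(C)O)c(O[Si](C(C)C)(C(C)C)C(C)C)cc2c1C(=O)CC(c1ccc(O[Si](C(C)C)(C(C)C)C(C)C)cc1O[Si](C(C)C)(C(C)C)C(C)C)O2
F11 | step 16 | (2R,4R)-cis-flavan-4-ol from the 2R epimer | COc1c(C[C@H](CC=C(C)C)C(C)(C)O)c(O[Si](C(C)C)(C(C)C)C(C)C)cc2c1[C@H](O)C[C@H](c1ccc(O[Si](C(C)C)(C(C)C)C(C)C)cc1O[Si](C(C)C)(C(C)C)C(C)C)O2
F12 | step 17 | fully desilylated (2S)-flavan-4-ol | COc1c(C[C@H](CC=C(C)C)C(C)(C)O)c(O)cc2c1C(O)C[C@@H](c1ccc(O)cc1O)O2
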